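A direct plan would read the target as a biaryl and would join two fully O-methylated halves by Suzuki coupling.
It would build the same C21 alkynyl aryl ketone twice, once as the ring-B bromide A1 and once as the ring-A pinacol boronate A2.
Coupling would give the biaryl diyne A3, hydrogenation the octamethyl ether A4, and BBr3 the free octaphenol.
Weakest would be the Suzuki union. An electron-rich bromide flanked by OMe would meet an electron-rich, ortho-alkynyl boronate, so protodeboronation and carbopalladation of the alkyne would compete, at the cost of both advanced halves.
Next would be the eightfold ether cleavage as the last step. Each incomplete cleavage would leave a partly methylated congener, and the air-sensitive bis-catechol would form in a large excess of BBr3 on the most precious material.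
Third would be the ring bromination, ring iodination and Miyaura borylation. These three steps would add no skeletal bond and would serve only to tell two identical monomers apart.

**Plan of the new route**
Rings: A = biaryl catechol (chain at C1, OH at C3/C4), B = biaryl acylresorcinol (acyl at C1, OH at C2/C6), C = outer catechol, D = outer acylresorcinol. The target is the A(C6)–B(C3) dehydrodimer of malabaricone C, two identical C21 units joined head to tail.
The retrosynthesis cuts this A–B bond first, as a C–H/C–H union of two unprotected monomers. It then cuts the monomer chain at C7–C8 (cross metathesis) and at C2–C3 (enolate alkylation).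
Enabling feature: each monomer has one ring that is easy to oxidise (the catechol, whose o-quinone has C6 as its only free β-carbon because C1 bears the chain). It also has one ring that is hard to oxidise but carbon-nucleophilic (the acylresorcinol, C3 = C5). Two electron-rich carbons are therefore joined by anodic polarity reversal of one of them.
No ring is built. Rings B/D are bought in 1 and rings A/C in 5, with all oxygens and the first side-chain carbon in place, and the A–B assembly arises only in the last step.
No halide, boronate, palladium biaryl coupling or O-protecting group occurs, so there are no handle steps and no final deprotection. One skeleton is made once and used twice.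

Key step: step 4

Assumption: the SMILES has no stereodescriptor, and the A–B axis has only two ortho substituents (the chain on ring A, one OH on ring B). It should rotate freely at room temperature, so the target is treated as achiral and no stereochemistry has to be set.

**Route**

Step 1
Reactants: 1 2',6'-dihydroxyacetophenone; 2 6-bromohex-1-ene
Product: 4 1-(2,6-dihydroxyphenyl)oct-7-en-1-one, via trilithium enolate bis(phenolate) 3 (not isolated)
Conditions: LDA (3.3 equiv), THF–DMPU, −78 → 0 °C; 2 (0.9 equiv), 0 °C → rt; 1 M HCl
Reagents that add atoms: none
Why: Polyanion (enolate) alkylation, in which three equivalents of LDA should convert 1 into 3, whose chelated lithium phenolates are sluggish while the terminal enolate carbon is the most nucleophilic site, so the primary bromide should be taken up by SN2 at carbon only, as in the known C-alkylation and C-acylation of polylithiated o-hydroxyacetophenones; no stereocentre is formed.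

Step 2
Reactants: 4 1-(2,6-dihydroxyphenyl)oct-7-en-1-one; 5 4-allylbenzene-1,2-diol (4-allylcatechol)
Product: 6 (E)-1-(2,6-dihydroxyphenyl)-9-(3,4-dihydroxyphenyl)non-7-en-1-one (E/Z mixture, drawn as E)
Conditions: 5 (3 equiv), Hoveyda–Grubbs II (3 mol %), AcOH (10 mol %), CH2Cl2, 40 °C, Ar purge
Reagents that add atoms: none
Why: Olefin cross metathesis of two unhindered terminal (type I) alkenes, in which the excess of cheap 5 should bias the statistical mixture toward the cross product, ruthenium carbenes tolerate free phenols and ketones, loss of ethene drives the exchange, and the alkene geometry is irrelevant because the double bond is saturated next.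

Step 3
Reactants: 6 (E)-1-(2,6-dihydroxyphenyl)-9-(3,4-dihydroxyphenyl)non-7-en-1-one
Product: 7 malabaricone C, 1-(2,6-dihydroxyphenyl)-9-(3,4-dihydroxyphenyl)nonan-1-one
Conditions: H2 (1 atm), 10% Pd/C, EtOAc, rt
Reagents that add atoms: none
Why: Heterogeneous catalytic hydrogenation should saturate the isolated disubstituted alkene at 1 atm, while the arenes and the aryl ketone, which is deactivated by two ortho hydroxyl groups and a strong internal hydrogen bond, should stay untouched; no stereocentre is formed.

Step 4
Reactants: 7 malabaricone C (two molecules: one is oxidised, one acts as the nucleophile)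
Product: 9 giganteone A, via malabaricone C o-quinone 8 (not isolated)
Conditions: graphite-felt anode, Pt cathode, divided cell (Nafion), +0.40 V vs Ag/AgCl, MeCN–0.2 M sodium phosphate buffer pH 7.5 (1:1), 0.1 M in 7, Ar, 10 °C, stopped at 0.5 F/mol; pH 4, EtOAc; unreacted 7 recycled
Reagents that add atoms: none
Why: At this potential only the catechol ring of 7 should lose two electrons and two protons (the hydrogen-bonded 2-acylresorcinol ring is oxidised several hundred millivolts higher), giving o-quinone 8, in which the formerly electron-rich C6 has become the β-carbon of an enone; the acylresorcinolate of a second molecule of 7, the only carbon nucleophile appreciably ionised at pH 7.5, should add through C3 (ortho to one oxygen, para to the other), and tautomerisation restores both arenes (EC mechanism, net C–H/C–H dehydrodimerisation with hydrogen evolved at the cathode). The closest known reaction types are the anodic or laccase-mediated oxidation of 4-methylcatechol in the presence of enolic and phenolic carbon nucleophiles, and the head-to-tail oxidative dimerisation of flavan-3-ols, in which the B-ring o-quinone is attacked at C6' by the meta-dioxygenated A ring of a second molecule. No ring is closed and no stereocentre is formed, and the new di-ortho-substituted axis rotates freely. Site selectivity on the electrophile rests on the chain at C1, which occupies the other β-carbon so that C6 is the only open 1,4-acceptor site and which also blocks the only β-position at which a re-oxidised adduct could close to a dibenzofuran; on the nucleophile C3 and C5 are equivalent, so a single constitution should result. O-attack is reversible whereas the C-adduct aromatises irreversibly, the neutral catechol rings are much weaker carbon nucleophiles than the acylresorcinolate, and the intramolecular alternative would need a 14-membered cyclophane, which the 0.1 M concentration disfavours. Selectivity against further coupling of 9, which still carries both kinds of ring, is secured only statistically, by stopping the charge early and recycling 7, while redox exchange between 8 and 7 is degenerate and harmless.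

**Compound list**

1 | 2',6'-dihydroxyacetophenone | CC(=O)c1c(O)cccc1O | starting material
2 | 6-bromohex-1-ene | C=CCCCCBr | starting material
3 | trilithium enolate bis(phenolate) of 1 | [Li+].[Li+].[Li+].C=C([O-])c1c([O-])cccc1[O-] | intermediate
4 | 1-(2,6-dihydroxyphenyl)oct-7-en-1-one | C=CCCCCCC(=O)c1c(O)cccc1O | intermediate
5 | 4-allylbenzene-1,2-diol | C=CCc1ccc(O)c(O)c1 | starting material
6 | (E)-1-(2,6-dihydroxyphenyl)-9-(3,4-dihydroxyphenyl)non-7-en-1-one | O=C(CCCCC/C=C/Cc1ccc(O)c(O)c1)c1c(O)cccc1O | intermediate
7 | malabaricone C | O=C(CCCCCCCCc1ccc(O)c(O)c1)c1c(O)cccc1O | intermediate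
8 | malabaricone C o-quinone, 4-[9-(2,6-dihydroxyphenyl)-9-oxononyl]cyclohexa-3,5-diene-1,2-dione | O=C(CCCCCCCCC1=CC(=O)C(=O)C=C1)c1c(O)cccc1O | intermediate
9 | giganteone A (achiral) | O=C(CCCCCCCCc1cc(O)c(O)cc1-c1ccc(O)c(C(=O)CCCCCCCCc2ccc(O)c(O)c2)c1O)c1c(O)cccc1O | target

**Total steps:** 4
**Longest linear sequence:** 4 (1 → 4 → 6 → 7 → 9)

**Steps most likely to fail**

Step 4. The product still carries two catechols and open acylresorcinol positions, so continued oxidation and coupling may grow oligomers at the expense of the dimer. The quinone may also decay by tautomerisation to the quinone methide or by addition of water if carbon attack is slow.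
- The fallback sets out from 7 and comes back at 9. It replaces statistical self-coupling by a directed cross-coupling of two differentiated partners.
- Part of 7 would be treated with 2,2-dimethoxypropane and catalytic TsOH in refluxing toluene. This should give the catechol acetonide 9-(2,2-dimethyl-1,3-benzodioxol-5-yl)-1-(2,6-dihydroxyphenyl)nonan-1-one F1, which cannot be oxidised at the working potential and can act only as the nucleophile.
- Free 7 would then be fed slowly, as the limiting quinone source, into an excess of F1 in the same cell, and the electrolysis could run to full consumption of 7.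
- This should give the ring-C acetonide of giganteone A F2, which holds a single oxidisable ring. Aqueous TFA would release 9.
- Any 7 that couples with itself is 9 already, so both channels converge.

Step 2. The allyl double bond may migrate into conjugation before metathesis, which would shorten the chain by one carbon. Homodimerisation and slow turnover through binding of the catechol to ruthenium may add to this.
- The fallback sets out from 1 (as its salt 3) and comes back at 7. It fixes the chain length by olefination and alkylation instead of metathesis.
- Wittig olefination of commercial 3,4-bis(benzyloxy)benzaldehyde with the ylide from (6-hydroxyhexyl)triphenylphosphonium bromide (NaHMDS, 2 equiv) would give (Z)-7-[3,4-bis(benzyloxy)phenyl]hept-6-en-1-ol F3.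
- Appel iodination (I2, PPh3, imidazole) would give (Z)-1,2-bis(benzyloxy)-4-(7-iodohept-1-en-1-yl)benzene F4.
- Alkylation of 3 with F4 would give (Z)-9-[3,4-bis(benzyloxy)phenyl]-1-(2,6-dihydroxyphenyl)non-8-en-1-one F5.
- Hydrogenation over Pd/C would saturate the alkene and cleave both benzyl ethers in one operation to give 7.

Step 1. The polylithium salt may be poorly soluble and the third deprotonation incomplete. O-alkylation, or proton transfer leading to double alkylation, may also intervene.
- The fallback sets out from 1 and comes back at 7. It avoids the polyanion by capping the phenols as benzyl ethers, which the hydrogenation of step 3 removes anyway.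
- BnBr and K2CO3 in DMF would give 1-[2,6-bis(benzyloxy)phenyl]ethanone F6.
- Its simple lithium enolate (LDA, 1.05 equiv) and 2 would give 1-[2,6-bis(benzyloxy)phenyl]oct-7-en-1-one F7.
- Cross metathesis with 5 as in step 2 would give (E)-1-[2,6-bis(benzyloxy)phenyl]-9-(3,4-dihydroxyphenyl)non-7-en-1-one F8.
- Hydrogenation over Pd/C would then deliver 7.

**Further compounds**

F1 | step 4 | 9-(2,2-dimethyl-1,3-benzodioxol-5-yl)-1-(2,6-dihydroxyphenyl)nonan-1-one | CC1(C)Oc2ccc(CCCCCCCCC(=O)c3c(O)cccc3O)cc2O1
F2 | step 4 | ring-C acetonide of giganteone A | O=C(CCCCCCCCc1cc(O)c(O)cc1-c1ccc(O)c(C(=O)CCCCCCCCc2ccc3OC(C)(C)Oc3c2)c1O)c1c(O)cccc1O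
F3 | step 2 | (Z)-7-[3,4-bis(benzyloxy)phenyl]hept-6-en-1-ol | OCCCCC/C=C\c1ccc(OCc2ccccc2)c(OCc2ccccc2)c1
F4 | step 2 | (Z)-1,2-bis(benzyloxy)-4-(7-iodohept-1-en-1-yl)benzene | ICCCCC/C=C\c1ccc(OCc2ccccc2)c(OCc2ccccc2)c1
F5 | step 2 | (Z)-9-[3,4-bis(benzyloxy)phenyl]-1-(2,6-dihydroxyphenyl)non-8-en-1-one | O=C(CCCCCC/C=C\c1ccc(OCc2ccccc2)c(OCc2ccccc2)c1)c1c(O)cccc1O
F6 | step 1 | 1-[2,6-bis(benzyloxy)phenyl]ethanone | CC(=O)c1c(OCc2ccccc2)cccc1OCc1ccccc1
F7 | step 1 | 1-[2,6-bis(benzyloxy)phenyl]oct-7-en-1-one | C=CCCCCCC(=O)c1c(OCc2ccccc2)cccc1OCc1ccccc1
F8 | step 1 | (E)-1-[2,6-bis(benzyloxy)phenyl]-9-(3,4-dihydroxyphenyl)non-7-en-1-one | O=C(CCCCC/C=C/Cc1ccc(O)c(O)c1)c1c(OCc2ccccc2)cccc1OCc1ccccc1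
A1 | direct plan | 1-(3-bromo-2,6-dimethoxyphenyl)-9-(3,4-dimethoxyphenyl)non-8-yn-1-one | COc1ccc(C#CCCCCCCC(=O)c2c(OC)ccc(Br)c2OC)cc1OC
A2 | direct plan | 1-(2,6-dimethoxyphenyl)-9-[4,5-dimethoxy-2-(4,4,5,5-tetramethyl-1,3,2-dioxaborolan-2-yl)phenyl]non-8-yn-1-one | COc1cc(B2OC(C)(C)C(C)(C)O2)c(C#CCCCCCCC(=O)c2c(OC)cccc2OC)cc1OC
A3 | direct plan | octamethylated biaryl diyne | COc1cc(-c2ccc(OC)c(C(=O)CCCCCCC#Cc3ccc(OC)c(OC)c3)c2OC)c(C#CCCCCCCC(=O)c2c(OC)cccc2OC)cc1OC
A4 | direct plan | giganteone A octamethyl ether | COc1cc(-c2ccc(OC)c(C(=O)CCCCCCCCc3ccc(OC)c(OC)c3)c2OC)c(CCCCCCCCC(=O)c2c(OC)cccc2OC)cc1OC
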